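I began with the amounts: the flask holds free catalyst at 1.00 mM against impurity at 1.4 mM, and each poisoning event removes one of each.

substrate 0.10 M; gas phase 12 mM (held); free catalyst 1 mol%; impurity 1.4 mM; time 2.0 h

* product at 2.0 h, in percent of the substrate charged
* concentration of dissolved gas in solution at 1.0 h, in percent of saturation
* the change that raises the amount of product at 2.0 h, in percent of the substrate charged most ("none" if none brings more than 2 percentage points) (zeta / theta / beta / none)
* amount of product at 2.0 h, in percent of the substrate charged, after theta

- zeta: doubling the transfer coefficient of step 4, all else as stated
- theta: doubling the amount of free catalyst, all else as stated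
- beta: doubling the saturation concentration of gas phase, all else as stated

    substrate + dissolved gas + free catalyst ⇌ free catalyst + product (K1 = 47 /M, k1 = 16000 /M²/min)
    free catalyst + impurity → spent catalyst (k2 = 195 /M/min)
    dissolved gas → decomposed reagent (k3 = 0.00214 /min)
    gas phase ⇌ dissolved gas, rate k4*(csat - [dissolved gas]) (k4 = 0.0138 /min, csat = 12 mM)

Who runs out first? Free catalyst is the smaller charge in this poisoning step, by a margin m = 0.400 mM. That difference stays fixed, so the ratio of free catalyst to impurity falls as an exponential in time, with the pairing lifetime τ, the inverse of the poisoning constant 195 /M/min times m: 12.8 min.

How long does the catalyst work? The run holds 9.36 such lifetimes, and by my reckoning free catalyst was down to 0.267 % of its charge at 1.0 h.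

How much product does that buy? Gas enters a solution still empty of it at 0.166 mM/min, and with the charges as they stand the forward rate of step 1 alone takes dissolved gas up with a half-life of 0.43 min, shorter than τ, so I let product follow the supply at first. After two lifetimes the uptake half-life had stretched to 10.1 min, against τ, so I stopped counting there and reckoned 4.25 % of product. By this count a doubled supply gave twice that figure, whereas doubled catalyst exceeds the impurity, and keeps working under a supply that reaches at most 19.9 % by 2.0 h into a solution kept empty, more than the doubled figure, so I chose theta.

The forecast gave 4 %, 36 %, theta and 13.2 %, holding that the catalyst “dies within about 30 minutes”.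

The simulation gave 3.91 %, 36.3 % and theta, which gains 9.3 percentage points against 3.1 points for zeta and 3.8 points for beta, with 13.2 % after theta; free catalyst stood at 0.267 % at 1.00 h.

The neighbouring flask, with 1.7 mol% of free catalyst, reverses the margin: catalyst now exceeds impurity by 0.300 mM, and the same count gives 7.02 lifetimes in the run. Impurity is now the smaller charge, so I reckoned 0.0158 % of it left. That flask kept 0.016 % of its impurity and 17.7 % of its free catalyst, and it reached 13.0 % of product.

All constants belong to no real substance; the run is a simulation.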